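The synthesis rests on cutting ring A at C5–C6 and C4a–C8a. Ring A shows three adjacent oxygen-bearing carbons (C8a–O1, C8–OMe, C7–OMe), then C6–H and C5–O. This sequence is the carbonyl and the two methoxy carbons of dimethyl squarate extended by an α-alkoxyvinyl group. The precursor is therefore racemic 4-chloro-2,3-dimethoxycyclobutenone. In one operation, Stille coupling with tributyl(1-ethoxyvinyl)stannane, 4π ring opening and 6π ring closure should give 5-ethoxy-2,3-dimethoxyphenol, in which every ring A oxygen is in place and chemically distinct. Fries acylation, Baker–Venkataraman annulation with a benzyl-protected ring B acid and a single BCl3 unmasking finish the flavone.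

Key step: step 3

Remark: the target has no stereocentre. The cyclobutenones that carry an sp3 ring carbon are racemates, and that centre disappears on ring opening. Flavone numbering is used for ring positions wherever it is named as such.

**Step 1**
Reactants: 1 dimethyl squarate (3,4-dimethoxycyclobut-3-ene-1,2-dione)
Product: 2 4-hydroxy-2,3-dimethoxycyclobut-2-en-1-one (racemic)
Conditions: LiAlH(OtBu)3 (1.05 equiv), THF, −78 °C; cold aq. NH4Cl
Reagents that add atoms: none
Why: Chemoselective 1,2-carbonyl reduction, in which the bulky, weakly reducing alkoxyaluminium hydride adds once to one of two equivalent carbonyl groups, the resulting alkoxide deactivates the ring toward a second hydride, and the buffered cold quench avoids acid-induced loss of methanol; the new stereocentre forms as a racemate and is erased in step 3.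

**Step 2**
Reactants: 2 4-hydroxy-2,3-dimethoxycyclobut-2-en-1-one
Product: 3 4-chloro-2,3-dimethoxycyclobut-2-en-1-one (racemic)
Conditions: SOCl2, pyridine, CH2Cl2, −20 to 0 °C
Reagents that add atoms: thionyl chloride, O=S(Cl)Cl
Why: Darzens-type chlorodehydroxylation, in which chloride displaces the chlorosulfite of 2 at the allylic α-keto carbon, and the cold, dry, pyridine-buffered medium should hold back ionisation and demethylation of the electron-rich ring; the stereocentre stays racemic and is erased in step 3.

**Step 3**
Reactants: 3 4-chloro-2,3-dimethoxycyclobut-2-en-1-one; 4 tributyl(1-ethoxyvinyl)stannane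
Product: 8 5-ethoxy-2,3-dimethoxyphenol, via 4-(1-ethoxyvinyl)-2,3-dimethoxycyclobut-2-en-1-one 5 (not isolated), via dienylketene 6 (not isolated), via cyclohexa-2,4-dienone 7 (not isolated)
Conditions: PdCl2(PhCN)2 (5 mol %), tri(2-furyl)phosphine (10 mol %), dioxane (dry, degassed, dilute), 50 °C, then 100 °C
Reagents that add atoms: none
Why: Zerovalent palladium, generated in situ from PdCl2(PhCN)2, ionises the allylic α-keto C–Cl bond of 3 to an η3-oxocyclobutenylpalladium chloride, the poorly donating furylphosphine accelerates transfer of the ethoxyvinyl group from tin, and reductive elimination makes the C5–C6 bond (flavone numbering) of 5. At 100 °C 5 opens in a conrotatory 4π process to dienylketene 6, the ketene carbon then bonds to the terminal CH2 in a disrotatory 6π electrocyclization that forms C4a–C8a and closes the six-membered carbocyclic ring A, and tautomerisation of dienone 7 gives phenol 8. The closest known reaction type is the Stille cross-coupling of 4-chlorocyclobutenones with alkenylstannanes followed by thermal benzannulation, a deoxy relative of the Moore rearrangement. No stereocentre is formed, and the one in 3 and 5 is erased on ring opening. Two selectivities are needed: the new bond must form at the hydrogen-bearing allyl terminus (cyclobutenone C4) and not at the methoxy-bearing one (cyclobutenone C2, which would end in the 3,4,5-trioxygenated phenol), which the lower steric demand at C4 and retention of the conjugated vinylogous ester should secure; and the vinyl group must rotate inward, which is secured because the outward ketene cannot cyclise and simply recloses to 5 until all material has passed through 6. Dry, dilute conditions protect the enol ether from hydrolysis and keep phenol 8 from adding to ketene 6.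

**Step 4**
Reactants: 8 5-ethoxy-2,3-dimethoxyphenol; 9 methoxyacetyl chloride
Product: 10 5-ethoxy-2,3-dimethoxyphenyl 2-methoxyacetate
Conditions: Et3N, CH2Cl2, 0 °C
Reagents that add atoms: none
Why: Base-mediated O-acylation (Schotten–Baumann type) of the only nucleophilic group in 8, which also lets the phenol be freed from tin residues as a stable ester.

**Step 5**
Reactants: 10 5-ethoxy-2,3-dimethoxyphenyl 2-methoxyacetate
Product: 12 1-(6-ethoxy-2-hydroxy-3,4-dimethoxyphenyl)-2-methoxyethan-1-one, via difluoroboron chelate 11 (not isolated)
Conditions: BF3·OEt2 (3 equiv), ClCH2CH2Cl, 70 °C; then MeOH/H2O, 60 °C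
Reagents that add atoms: none
Why: Fries rearrangement under thermodynamic control, in which BF3 binds the carbonyl and α-methoxy oxygens of the ester so that the acyl group is passed on without a free acylium ion that could lose CO, only one ortho carbon (future C4a) is unsubstituted, and the six-membered chelate 11 is the sink into which any twisted para ketone formed reversibly at the future C6 should drain.

**Step 6**
Reactants: 13 2,3-dihydroxybenzoic acid
Product: 15 2,3-bis(benzyloxy)benzoic acid, via benzyl 2,3-bis(benzyloxy)benzoate 14 (not isolated)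
Conditions: BnBr (3.3 equiv), K2CO3, acetone, reflux; filter, concentrate; NaOH, MeOH/H2O, reflux; aq. HCl
Reagents that add atoms: benzyl bromide, BrCc1ccccc1; sodium hydroxide, [Na+].[OH-] (one carboxyl oxygen)
Why: Williamson alkylation benzylates both phenols and the carboxylate, and saponification then cleaves only the ester because aryl benzyl ethers are inert to hydroxide.

**Step 7**
Reactants: 15 2,3-bis(benzyloxy)benzoic acid; 12 1-(6-ethoxy-2-hydroxy-3,4-dimethoxyphenyl)-2-methoxyethan-1-one
Product: 17 3-ethoxy-5,6-dimethoxy-2-(2-methoxyacetyl)phenyl 2,3-bis(benzyloxy)benzoate, via 2,3-bis(benzyloxy)benzoyl chloride 16 (not isolated)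
Conditions: (COCl)2, DMF (cat.), CH2Cl2, 0 °C to rt, evaporate; then 12, pyridine, DMAP (cat.), 60 °C
Reagents that add atoms: none
Why: Vilsmeier-catalysed acid chloride formation followed by DMAP-catalysed esterification, the acyl chloride being chosen because the phenol of 12 is hydrogen-bonded to the ketone and flanked by two ortho substituents.

**Step 8**
Reactants: 17 3-ethoxy-5,6-dimethoxy-2-(2-methoxyacetyl)phenyl 2,3-bis(benzyloxy)benzoate
Product: 19 2-[2,3-bis(benzyloxy)phenyl]-5-ethoxy-3,7,8-trimethoxy-4H-chromen-4-one, via 1,3-diketone 18 (not isolated)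
Conditions: KOH (powdered), pyridine, 50 °C; aq. HCl; then NaOAc, AcOH, reflux
Reagents that add atoms: none
Why: Baker–Venkataraman rearrangement (intramolecular Claisen transfer of the aroyl group from oxygen to the α-methoxy enolate carbon) followed by cyclodehydration, in which ring C can close in one direction only because the C8a oxygen is the single free phenol, the buffered acetic acid spares the benzyl ethers, and the labile stereocentre of 18 vanishes on dehydration.

**Step 9**
Reactants: 19 2-[2,3-bis(benzyloxy)phenyl]-5-ethoxy-3,7,8-trimethoxy-4H-chromen-4-one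
Product: 20 5,2',3'-trihydroxy-3,7,8-trimethoxyflavone
Conditions: BCl3 (1 M in CH2Cl2, about 6 equiv), C6HMe5 (6 equiv), CH2Cl2, −78 to 0 °C; then MeOH/H2O
Reagents that add atoms: none
Why: Lewis acid ether cleavage, in which BCl3 removes both benzyl ethers at low temperature while pentamethylbenzene traps the benzyl cations before they alkylate C6, boron bridging the C4 carbonyl and O5 then activates only the peri ethyl ether toward chloride on warming, the unchelated 7- and 8-methoxyls and the less well chelated 3-methoxyl should persist, and the cold aprotic medium excludes a Wessely–Moser rearrangement.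

**Compound list**
1 | dimethyl squarate | COC1=C(OC)C(=O)C1=O | starting material
2 | 4-hydroxy-2,3-dimethoxycyclobut-2-en-1-one (racemic) | COC1=C(OC)C(O)C1=O | intermediate
3 | 4-chloro-2,3-dimethoxycyclobut-2-en-1-one (racemic) | COC1=C(OC)C(Cl)C1=O | intermediate
4 | tributyl(1-ethoxyvinyl)stannane | CCCC[Sn](CCCC)(CCCC)C(=C)OCC | starting material
5 | 4-(1-ethoxyvinyl)-2,3-dimethoxycyclobut-2-en-1-one (racemic, not isolated) | CCOC(=C)C1C(OC)=C(OC)C1=O | intermediate
6 | (3E)-5-ethoxy-2,3-dimethoxyhexa-1,3,5-trien-1-one, the dienylketene with the vinyl group cis to the ketene carbon chain (not isolated) | O=C=C(OC)/C(OC)=C\C(=C)OCC | intermediate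
7 | 5-ethoxy-2,3-dimethoxycyclohexa-2,4-dien-1-one (not isolated) | O=C1CC(OCC)=CC(OC)=C1OC | intermediate
8 | 5-ethoxy-2,3-dimethoxyphenol | CCOc1cc(O)c(OC)c(OC)c1 | intermediate
9 | methoxyacetyl chloride | COCC(=O)Cl | starting material
10 | 5-ethoxy-2,3-dimethoxyphenyl 2-methoxyacetate | CCOc1cc(OC)c(OC)c(OC(=O)COC)c1 | intermediate
11 | difluoroboron chelate of 12, boron bound to the phenolate oxygen and the ketone oxygen (not isolated) | CCOc1cc(OC)c(OC)c2O[B-](F)(F)[O+]=C(COC)c12 | intermediate
12 | 1-(6-ethoxy-2-hydroxy-3,4-dimethoxyphenyl)-2-methoxyethan-1-one | CCOc1cc(OC)c(OC)c(O)c1C(=O)COC | intermediate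
13 | 2,3-dihydroxybenzoic acid | O=C(O)c1cccc(O)c1O | starting material
14 | benzyl 2,3-bis(benzyloxy)benzoate (not isolated) | O=C(OCc1ccccc1)c1cccc(OCc2ccccc2)c1OCc1ccccc1 | intermediate
15 | 2,3-bis(benzyloxy)benzoic acid | O=C(O)c1cccc(OCc2ccccc2)c1OCc1ccccc1 | intermediate
16 | 2,3-bis(benzyloxy)benzoyl chloride (not isolated) | O=C(Cl)c1cccc(OCc2ccccc2)c1OCc1ccccc1 | intermediate
17 | 3-ethoxy-5,6-dimethoxy-2-(2-methoxyacetyl)phenyl 2,3-bis(benzyloxy)benzoate | CCOc1cc(OC)c(OC)c(OC(=O)c2cccc(OCc3ccccc3)c2OCc2ccccc2)c1C(=O)COC | intermediate
18 | 1-[2,3-bis(benzyloxy)phenyl]-3-(6-ethoxy-2-hydroxy-3,4-dimethoxyphenyl)-2-methoxypropane-1,3-dione (configurationally labile, not isolated) | CCOc1cc(OC)c(OC)c(O)c1C(=O)C(OC)C(=O)c1cccc(OCc2ccccc2)c1OCc1ccccc1 | intermediate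
19 | 2-[2,3-bis(benzyloxy)phenyl]-5-ethoxy-3,7,8-trimethoxy-4H-chromen-4-one | CCOc1cc(OC)c(OC)c2oc(-c3cccc(OCc4ccccc4)c3OCc3ccccc3)c(OC)c(=O)c12 | intermediate
20 | 5,2',3'-trihydroxy-3,7,8-trimethoxyflavone | COc1cc(O)c2c(=O)c(OC)c(-c3cccc(O)c3O)oc2c1OC | target

Total step count: 9
Longest linear sequence: 8 (steps 1 to 5 and 7 to 9)

**Steps most likely to fail**

**Step 3.** Three things may go wrong:
- The α-substituted stannane may transfer its group slowly, so that the oxocyclobutenylpalladium species decays.
- Bond formation may drift to the methoxy-bearing allyl terminus.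
- The enol ether may hydrolyse before the ring opens.

The fallback runs from 1 back to 10 and introduces the C6 hydrogen after the benzannulation instead of before it. 1-Ethoxyvinyllithium (ethyl vinyl ether, t-BuLi, THF, −78 to 0 °C) is added to 1 at −78 °C to give 4-(1-ethoxyvinyl)-4-hydroxy-2,3-dimethoxycyclobut-2-en-1-one F1. Moore rearrangement in refluxing toluene under argon, in which the hydroxyl turns outward and the vinyl group inward, should give 5-ethoxy-2,3-dimethoxybenzene-1,4-diol F2. The less hindered hydroxyl, the one next to the ring C–H, is acylated with 9 (1 equiv, pyridine, CH2Cl2, −40 °C) to 5-ethoxy-4-hydroxy-2,3-dimethoxyphenyl 2-methoxyacetate F3. The remaining hydroxyl is converted with Tf2O and pyridine into 5-ethoxy-2,3-dimethoxy-4-(trifluoromethylsulfonyloxy)phenyl 2-methoxyacetate F4. Palladium-catalysed formate reduction (Pd(OAc)2, dppf, HCO2H, Et3N, DMF, 60 °C) then replaces the triflate by hydrogen and gives 10.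

**Step 2.** Activation of the hydroxyl may trigger ionisation to the methoxy-stabilised cyclobutenyl cation. Chloride attack on a methyl group would then dealkylate the ring irreversibly. The same degradation may occur during purification or storage of the chloride.

The fallback runs from 2 back to 8 and replaces the halide by an allylic ester made under basic, non-ionising conditions. Acetylation (Ac2O, pyridine, DMAP cat., CH2Cl2, 0 °C) gives 2,3-dimethoxy-4-oxocyclobut-2-en-1-yl acetate F5. This is coupled with 4 in the manner of the Stille coupling of allylic acetates (Pd2(dba)3, tri(2-furyl)phosphine, LiCl, dioxane/DMF, 50 °C, then 100 °C). LiCl turns the allylpalladium acetate into the same chloride complex as in step 3, so that 5, 6 and 7 follow and 8 results.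

**Step 5.** Three things may go wrong:
- The acyl group may settle para to the phenolic oxygen and fail to equilibrate.
- The methoxyacetyl unit may lose CO, and the fragment may then alkoxymethylate the ring.
- The ethyl ether next to the new carbonyl may be cleaved prematurely, which would reopen the direction of ring C closure.

The fallback runs from 8 back to 12 and replaces electrophilic substitution by directed ortho-metalation. MOMCl and iPr2NEt (CH2Cl2, 0 °C) give 5-ethoxy-1,2-dimethoxy-3-(methoxymethoxy)benzene F6. n-BuLi with TMEDA (THF, 0 °C) should lithiate the carbon flanked by the chelating acetal and the ethoxy group. Weinreb ketone synthesis with N,2-dimethoxy-N-methylacetamide (−78 °C) then gives 1-[6-ethoxy-3,4-dimethoxy-2-(methoxymethoxy)phenyl]-2-methoxyethan-1-one F7. HCl in MeOH at rt removes the acetal and returns 12.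

**Further compounds**
F1 | step 3 | 4-(1-ethoxyvinyl)-4-hydroxy-2,3-dimethoxycyclobut-2-en-1-one (racemic) | CCOC(=C)C1(O)C(OC)=C(OC)C1=O
F2 | step 3 | 5-ethoxy-2,3-dimethoxybenzene-1,4-diol | CCOc1cc(O)c(OC)c(OC)c1O
F3 | step 3 | 5-ethoxy-4-hydroxy-2,3-dimethoxyphenyl 2-methoxyacetate | CCOc1cc(OC(=O)COC)c(OC)c(OC)c1O
F4 | step 3 | 5-ethoxy-2,3-dimethoxy-4-(trifluoromethylsulfonyloxy)phenyl 2-methoxyacetate | CCOc1cc(OC(=O)COC)c(OC)c(OC)c1OS(=O)(=O)C(F)(F)F
F5 | step 2 | 2,3-dimethoxy-4-oxocyclobut-2-en-1-yl acetate (racemic) | CC(=O)OC1C(OC)=C(OC)C1=O
F6 | step 5 | 5-ethoxy-1,2-dimethoxy-3-(methoxymethoxy)benzene | CCOc1cc(OC)c(OC)c(OCOC)c1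
F7 | step 5 | 1-[6-ethoxy-3,4-dimethoxy-2-(methoxymethoxy)phenyl]-2-methoxyethan-1-one | CCOc1cc(OC)c(OC)c(OCOC)c1C(=O)COC
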